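## The problem

The target 24 is a 6α-acetoxy-9α-hydroxy labdane: a trans-fused decalin (rings A and B) whose C9 carries a two-carbon chain that ends at the α-carbon of a butenolide. Five stereocentres sit on the bicycle (C5, C6, C8, C9, C10); C10 is quaternary, its neighbour C9 is a fully substituted carbinol with an axial hydroxyl, and the C6 acetate, the C8 methyl and the C9 chain are all equatorial. C5 and C10 have to be made together and in absolute terms; once the trans fusion exists it can steer C9 (through a ring closure that can equilibrate) and C8 (the equatorial methyl is the stable epimer), whereas C6 gets no dependable bias from its neighbours and needs reagent control. The butenolide is a Michael acceptor with an acidic γ-position and the secondary acetate does not survive organometallic reagents or strong base, so both must come last. The α-ketol and the β-silyloxy carbonyl units that appear on the way are themselves base-sensitive (acyloin shift, β-elimination). Ring A carries no function, so nothing placed on it may need removing later. The feature that opens the route is the C8–C9 pair of ring B: C9 is a tertiary alcohol and C8 bears only a methyl group and a hydrogen, so C8 can be raised to the ketone level. Ring B is then a cyclic α-ketol whose C8–C9 bond links two carbonyl carbons, which is the retron of an aldehyde–ketone benzoin closure.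

## Retrosynthesis

**C12–C13.** The first cut separates the chain methylene C12 from the α-carbon of the butenolide, giving primary iodide 22 and 3-bromofuran-2(5H)-one 23. Building the lactone stepwise on the chain would expose the acetate and the tertiary alcohol to enolate chemistry; this cut removes the whole sensitive unit at once and hands it to a four-carbon commercial piece. The forward step must join an sp3 and an sp2 electrophile without base: a nickel-catalysed reductive coupling.

**Functional-group order, 22 back to 18.** Iodide 22 comes from alcohol 21, freed by hydrogenolysis of benzyl ether 20. The acetate of 20 is put on diol 19, which comes from silyl ether 18. A silyl group on O6 and a benzyl group on O12 let the acetate be installed on the only acylable hydroxyl before the primary alcohol is unmasked. No skeletal bond changes.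

**C8–C17.** The C8 methyl of 18 is cut as a methylene: 18 from exocyclic alkene 17, and 17 from ketone 16. A methyl nucleophile added to the ketone would leave a tertiary alcohol to remove; the alkene route needs only two hydrogens. The forward hydrogenation must deliver hydrogen to C8 from the β face, against the axial C10 methyl. Surface or hydroxyl-directed hydrogenation would do the opposite, so a radical hydrogen-atom-transfer reduction is specified. The methylenation must be non-basic.

**C8–C9, the strategic cut.** In 16 the two ring-B carbons C8 and C9 are both at carbonyl-derived oxidation levels, so the bond between them is cut with reversal of polarity at C8. This leads to keto aldehyde 15. The neighbouring cuts are worse: C9–C10 would join a quaternary carbon to a fully substituted one, and C7–C8 or C5–C6 closures would not create the C9 carbinol. The cut removes ring B and the C9 stereocentre and leaves a monocyclic ring A with two trans arms. The forward step asks that the aldehyde act as acyl-anion donor, that a hindered ketone accept it, and that the C9 chain end up equatorial.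

**The ketone arm, 15 back to 10.** The aldehyde of 15 is the cleavage product of the terminal alkene of 13. C11–C12 is cut next, giving methyl ketone 12 and a benzyloxymethyl electrophile. A 2-benzyloxyethyl organometallic would lose benzyloxide by β-elimination, whereas 12 has a single enolisable side. C9–C11 is cut to acid 11 and a methyl organometallic, and 11 is the demethylated form of ester 10. Each precursor is one carbon unit simpler; the forward steps are an enolate alkylation and the conversion of a hindered acid into a methyl ketone.

**C6–C7.** Silyl ether 10 is the protected form of homoallylic alcohol 9, cut at C6–C7 to aldehyde 7 and an allyl nucleophile. An aldol cut at the same bond would put C8 at the ester level and add redox steps. The forward reaction must set C6 by reagent control on a hindered aldehyde: an allylboration with a pinene-derived borane.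

**Ring A.** Aldehyde 7 is the hydrogenated form of cyclohexene 6, which is cut at C1–C10 and C4–C5 into enal ester 4 and 4-methylpenta-1,3-diene 5. The (E) geometry of 4 becomes the trans relation of the two arms and the cis relation of the C10 methyl to C6. A dienophile with two ester groups would leave two hindered esters to tell apart; 4 has the arms differentiated from the start. Activation through its aldehyde also makes electronic and steric regiocontrol agree: the unsubstituted diene terminus goes to the enal β-carbon (C10) and the dimethylated terminus to C5. A chiral Lewis acid supplies the absolute configuration. Enal 4 comes from acetal 3, the Wittig product of 2,2-dimethoxyacetaldehyde 1 and ylide 2.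

## Roads not taken

Alternative 1: Ring A is cut at C3–C4, and the decalin is traced to the pinane chiral pool. The enone (1R,5R)-verbenone A1 takes an allyl group at the future C10 to give cyclobutyl ketone A2. TiCl4 then opens the strained cyclobutane bond to a titanium enolate and a tertiary cation, which the allyl group captures to give chlorodecalone A3.
- Merits: C5 and C10 come from A1 without asymmetric catalysis, and the trans-decalin with its gem-dimethyl group is reached in two steps. In speed to the bicycle and in certainty of absolute configuration this road is better than the chosen one.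
- Weak points: A3 has a chloride at C2 to remove, nothing at C6, and an unsubstituted C9 methylene beside the quaternary centre. C9 would need both a chain and a hydroxyl, on the more hindered α-side of a ketone that enolises toward C7. C6 would need oxidation β to the ketone.
- Comparison: the chosen plan answers with a ring closure in which the C6, C8 and C9 oxygens are already in place, so no oxidation campaign follows on a finished decalin.

Alternative 2: Both rings are cut at once (C4–C5 and C9–C10). The acyclic keto ester A4 is protonated at its terminal alkene by a chiral BINOL-derived acid paired with SnCl4 and cyclises to bicyclic β-keto ester A5.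
- Merits: three stereocentres and two rings in one step from a geranyl-derived chain. The β-keto ester is well set up for α-hydroxylation to the C9 carbinol, with the ester carbon serving as C11. In step count to the decalin it clearly beats the chosen plan.
- Weak points: C6 is an unactivated methylene in A5, and an oxygen placed there beforehand would sit allylic to the alkene that must carry the cation. Enantioselectivity with a non-aromatic terminator and a stoichiometric chiral acid is less secure. C12 still has to be added by homologation.
- Comparison: the chosen plan is longer to the bicycle but carries the C6 oxygen from the first carbonyl addition and needs no late C–H oxidation.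

Alternative 3: Ring A is cut at C1–C10 and C4–C5, as in the chosen plan, but the dienophile is ring B itself. The quinone 2,6-dimethyl-1,4-benzoquinone A6 and diene 5 combine under a chiral oxazaborolidinium Lewis acid to give the cis-fused enedione A7.
- Merits: one step gives both rings with the C17 methyl, a C6 carbonyl and a C9 carbonyl in place, and A6 is a cheap commercial compound. C5 and C8 are epimerisable toward the trans-fused, equatorial-methyl arrangement. In oxidation-pattern economy and step count this is the strongest competitor, and it shares the diene and its risk with the chosen plan.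
- Weak points: the chain must be added to the C9 ketone, which is flanked by the quaternary C10. The open face of that ketone is α, so addition would put the chain α and the hydroxyl β, the reverse of the target. The two ketones of A7 must also be told apart and the ring fusion inverted.
- Comparison: the chosen plan answers with C9 formed in a ring closure that can equilibrate to the chain-equatorial, hydroxyl-axial epimer.

Key step: step 11

Assumption 1: the oxazaborolidinium salt of step 3 is taken to act on an s-trans enal held by a formyl C–H···O contact; the sense of induction for this β,β-disubstituted enal must be confirmed on 6, and the enantiomer of the salt is chosen by that trial.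

Assumption 2: the (5aS,10bR)-triazolium salt is taken as the enantiomer matched to 15 in step 11; since the closure is reversible and the substrate itself favours the 9α-alcohol, its antipode would be used if it proves the better partner.

## Route

Step 1
Reactants: 1 2,2-dimethoxyacetaldehyde; 2 methyl 2-(triphenylphosphoranylidene)propanoate
Product: 3 methyl (E)-4,4-dimethoxy-2-methylbut-2-enoate
Conditions: CH2Cl2 (aqueous 60% solution of 1 used as supplied), rt
Reagents that add atoms: none
Why: Wittig olefination with a stabilised α-branched ylide, which gives the (E)-trisubstituted enoate; this places the acetal carbon cis to the methyl group, as the trans arms of ring A later require.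

Step 2
Reactants: 3 methyl (E)-4,4-dimethoxy-2-methylbut-2-enoate
Product: 4 methyl (E)-2-methyl-4-oxobut-2-enoate
Conditions: 1 M aq. HCl, THF, 0 °C → rt
Reagents that add atoms: water, O
Why: Acid-catalysed acetal hydrolysis; mild acid and short contact keep the (E) geometry, and the enal ester is used without storage.

Step 3
Reactants: 4 methyl (E)-2-methyl-4-oxobut-2-enoate; 5 4-methylpenta-1,3-diene
Product: 6 methyl (1S,6S)-6-formyl-1,5,5-trimethylcyclohex-3-ene-1-carboxylate
Conditions: 1-(2-methylphenyl)-3,3-diphenyltetrahydro-1H,3H-pyrrolo[1,2-c][1,3,2]oxazaborole protonated by HN(SO2CF3)2 (20 mol %, used as whichever enantiomer furnishes (1S,6S)-6), 5 (3 equiv), CH2Cl2, −78 → −20 °C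
Reagents that add atoms: none
Why: Catalytic enantioselective Diels–Alder reaction of an enal bound to a chiral oxazaborolidinium Lewis acid. The unsubstituted diene terminus bonds to the enal β-carbon (C10) and the dimethylated terminus to the α-carbon (C5), so electronic and steric preferences agree. The (E)-dienophile fixes the formyl group trans to the ester, and the catalyst's face selection sets C5 and C10 in absolute terms.

Step 4
Reactants: 6 methyl (1S,6S)-6-formyl-1,5,5-trimethylcyclohex-3-ene-1-carboxylate
Product: 7 methyl (1S,2S)-2-formyl-1,3,3-trimethylcyclohexane-1-carboxylate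
Conditions: H2 (1 atm), Pd/C (5 mol %), EtOAc, rt
Reagents that add atoms: none
Why: Heterogeneous hydrogenation of the cis-disubstituted ring alkene; the hindered aldehyde and the ester are not reduced under these conditions and no stereocentre is touched.

Step 5
Reactants: 7 methyl (1S,2S)-2-formyl-1,3,3-trimethylcyclohexane-1-carboxylate
Product: 9 methyl (1S,2S)-2-[(1S)-1-hydroxybut-3-en-1-yl]-1,3,3-trimethylcyclohexane-1-carboxylate, via diisopinocampheylborinate ester 8 (not isolated)
Conditions: (−)-B-methoxydiisopinocampheylborane, CH2=CHCH2MgBr, Et2O, −78 °C; then 7, −78 °C; then 30% H2O2, pH 7 phosphate buffer, MeOH, 0 °C → rt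
Reagents that add atoms: allylmagnesium bromide, C=CC[Mg]Br
Why: Brown allylboration through a chair six-membered transition state. The borane of the (+)-α-pinene series attacks the Si face of the aldehyde and sets C6 as (S) by reagent control, since the α-carbon has two large flanks and no strong bias of its own. The neutral oxidative work-up avoids lactonisation of the γ-hydroxy ester.

Step 6
Reactants: 9 methyl (1S,2S)-2-[(1S)-1-hydroxybut-3-en-1-yl]-1,3,3-trimethylcyclohexane-1-carboxylate
Product: 10 methyl (1S,2S)-2-[(1S)-1-(tert-butyldimethylsilyloxy)but-3-en-1-yl]-1,3,3-trimethylcyclohexane-1-carboxylate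
Conditions: t-BuMe2SiOSO2CF3, 2,6-lutidine, CH2Cl2, −78 → 0 °C
Reagents that add atoms: tert-butyldimethylsilyl trifluoromethanesulfonate, CC(C)(C)[Si](C)(C)OS(=O)(=O)C(F)(F)F
Why: Silylation of a hindered secondary alcohol with the silyl triflate; the ether survives the organolithium steps and removes the risk of lactone formation with the neighbouring ester.

Step 7
Reactants: 10 methyl (1S,2S)-2-[(1S)-1-(tert-butyldimethylsilyloxy)but-3-en-1-yl]-1,3,3-trimethylcyclohexane-1-carboxylate
Product: 11 (1S,2S)-2-[(1S)-1-(tert-butyldimethylsilyloxy)but-3-en-1-yl]-1,3,3-trimethylcyclohexane-1-carboxylic acid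
Conditions: n-PrSLi (from n-PrSH and n-BuLi), HMPA, rt; then cold 1 M aq. HCl
Reagents that add atoms: none
Why: SN2 dealkylation of a methyl ester by thiolate at the O-methyl carbon, the standard answer to esters on quaternary carbons that resist saponification; silyl ether and alkene are inert.

Step 8
Reactants: 11 (1S,2S)-2-[(1S)-1-(tert-butyldimethylsilyloxy)but-3-en-1-yl]-1,3,3-trimethylcyclohexane-1-carboxylic acid
Product: 12 1-{(1S,2S)-2-[(1S)-1-(tert-butyldimethylsilyloxy)but-3-en-1-yl]-1,3,3-trimethylcyclohexyl}ethan-1-one
Conditions: MeLi (3.5 equiv), Et2O, 0 °C → rt; inverse quench into cold 1 M aq. HCl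
Reagents that add atoms: methyllithium, [Li]C
Why: Methyllithium adds to the lithium carboxylate to give a dilithio gem-diolate that cannot add a second equivalent and collapses to the methyl ketone on work-up; C10 is quaternary, so nothing can epimerise.

Step 9
Reactants: 12 1-{(1S,2S)-2-[(1S)-1-(tert-butyldimethylsilyloxy)but-3-en-1-yl]-1,3,3-trimethylcyclohexyl}ethan-1-one
Product: 13 3-(benzyloxy)-1-{(1S,2S)-2-[(1S)-1-(tert-butyldimethylsilyloxy)but-3-en-1-yl]-1,3,3-trimethylcyclohexyl}propan-1-one
Conditions: LiN(iPr)2, THF, −78 °C; then BnOCH2Cl, −78 → −20 °C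
Reagents that add atoms: benzyl chloromethyl ether, ClCOCc1ccccc1
Why: C-alkylation of a lithium enolate with an α-chloro ether in THF without polar additive; the ketone has one enolisable side (the methyl group), so C11–C12 forms without regiochemical choice and O12 arrives already benzylated.

Step 10
Reactants: 13 3-(benzyloxy)-1-{(1S,2S)-2-[(1S)-1-(tert-butyldimethylsilyloxy)but-3-en-1-yl]-1,3,3-trimethylcyclohexyl}propan-1-one
Product: 15 (3S)-3-[(1S,2S)-2-(3-benzyloxypropanoyl)-2,6,6-trimethylcyclohexyl]-3-(tert-butyldimethylsilyloxy)propanal, via vicinal diol 14 (not isolated)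
Conditions: OsO4 (2 mol %), NaIO4 (4 equiv), 2,6-lutidine, dioxane/H2O 3:1, rt
Reagents that add atoms: osmium tetroxide, O=[Os](=O)(=O)=O; sodium periodate, [Na+].[O-]I(=O)(=O)=O
Why: Lemieux–Johnson oxidation: dihydroxylation of the only alkene and periodate cleavage of the diol give the C8 aldehyde; the lutidine-buffered medium spares the benzyl ether, the silyl ether and the β-silyloxy aldehyde.

Step 11
Reactants: 15 (3S)-3-[(1S,2S)-2-(3-benzyloxypropanoyl)-2,6,6-trimethylcyclohexyl]-3-(tert-butyldimethylsilyloxy)propanal
Product: 16 9β-(2-benzyloxyethyl)-6α-(tert-butyldimethylsilyloxy)-9α-hydroxy-4,4,10β-trimethyl-trans-decalin-8-one (labdane numbering; 5S,6S,9S,10S)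
Conditions: (5aS,10bR)-2-(pentafluorophenyl)-5a,10b-dihydro-4H,6H-indeno[2,1-b][1,2,4]triazolo[4,3-d][1,4]oxazin-2-ium tetrafluoroborate (20 mol %), iPr2NEt (20 mol %), toluene (0.02 M), 40 °C
Reagents that add atoms: none
Why: The carbene freed from the triazolium salt adds to the C8 aldehyde, the only carbonyl that can give a hydroxy-enamine (acyl-anion equivalent); this carbon nucleophile attacks the C9 ketone, and proton transfer with loss of the carbene leaves the α-ketol. The closest known reaction type is the intramolecular crossed aldehyde–ketone benzoin cyclisation of keto aldehydes under triazolium carbene catalysis. Ring B closes in the 6-exo-trig mode through a chair, and ring A, with its two arms trans and equatorial, already holds C8 within reach of C9. The one new stereocentre, C9, is set by this chair: the 2-benzyloxyethyl group takes the equatorial site and the carbonyl oxygen the axial site anti to the axial C10 methyl, while the C6 silyloxy group stays equatorial. The chiral carbene is chosen to reinforce this face, and because the addition is reversible the epimers can drain toward the chain-equatorial 9α-alcohol. The step needs the aldehyde as donor and the ketone as acceptor without aldehyde dimerisation; the ketone cannot form the acyl-anion equivalent, and high dilution and the branched surroundings of the aldehyde suppress the dimer. It also needs two β-alkoxy carbonyl units to survive, which a weak amine base in catalytic amount secures.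

Step 12
Reactants: 16 9β-(2-benzyloxyethyl)-6α-(tert-butyldimethylsilyloxy)-9α-hydroxy-4,4,10β-trimethyl-trans-decalin-8-one
Product: 17 9β-(2-benzyloxyethyl)-6α-(tert-butyldimethylsilyloxy)-4,4,10β-trimethyl-8-methylidene-trans-decalin-9α-ol (labdane numbering; 5S,6S,9R,10S)
Conditions: Zn, CH2Br2, TiCl4, THF/CH2Cl2, 0 °C → rt
Reagents that add atoms: dibromomethane, BrCBr
Why: Takai–Lombardo methylenation; the non-basic gem-dimetallic reagent olefinates hindered ketones in the presence of a free hydroxyl, which avoids the acyloin shift and the β-elimination of silanol that a basic ylide would invite.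

Step 13
Reactants: 17 9β-(2-benzyloxyethyl)-6α-(tert-butyldimethylsilyloxy)-4,4,10β-trimethyl-8-methylidene-trans-decalin-9α-ol
Product: 18 9β-(2-benzyloxyethyl)-6α-(tert-butyldimethylsilyloxy)-4,4,8α,10β-tetramethyl-trans-decalin-9α-ol (labdane numbering; 5S,6S,8R,9R,10S)
Conditions: Mn(dpm)3 (10 mol %; dpm = 2,2,6,6-tetramethylheptane-3,5-dionate), PhSiH3 (1.5 equiv), t-BuOOH (1.5 equiv), i-PrOH, rt, argon
Reagents that add atoms: none
Why: Hydrogen-atom-transfer hydrogenation of a 1,1-disubstituted alkene. A hydrogen atom adds to C17, and the tertiary C8 radical takes the second hydrogen so that the methyl group ends equatorial (8α), the thermodynamically preferred outcome. Surface or hydroxyl-directed hydrogenation would add from the α face and give the axial methyl.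

Step 14
Reactants: 18 9β-(2-benzyloxyethyl)-6α-(tert-butyldimethylsilyloxy)-4,4,8α,10β-tetramethyl-trans-decalin-9α-ol
Product: 19 9β-(2-benzyloxyethyl)-4,4,8α,10β-tetramethyl-trans-decalin-6α,9α-diol (labdane numbering; 5S,6S,8R,9R,10S)
Conditions: Bu4NF, THF, 50 °C
Reagents that add atoms: none
Why: Fluoride cleavage of the silyl ether; the benzyl ether and the tertiary alcohol are untouched.

Step 15
Reactants: 19 9β-(2-benzyloxyethyl)-4,4,8α,10β-tetramethyl-trans-decalin-6α,9α-diol
Product: 20 6α-acetoxy-9β-(2-benzyloxyethyl)-4,4,8α,10β-tetramethyl-trans-decalin-9α-ol (labdane numbering; 5S,6S,8R,9R,10S)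
Conditions: Ac2O, 4-(dimethylamino)pyridine (10 mol %), pyridine, rt
Reagents that add atoms: acetic anhydride, CC(=O)OC(C)=O
Why: Nucleophile-catalysed acetylation; the equatorial secondary C6 hydroxyl reacts, while the axial tertiary C9 hydroxyl next to a quaternary carbon does not at room temperature.

Step 16
Reactants: 20 6α-acetoxy-9β-(2-benzyloxyethyl)-4,4,8α,10β-tetramethyl-trans-decalin-9α-ol
Product: 21 6α-acetoxy-9β-(2-hydroxyethyl)-4,4,8α,10β-tetramethyl-trans-decalin-9α-ol (labdane numbering; 5S,6S,8R,9R,10S)
Conditions: H2 (1 atm), Pd/C (10 mol %), EtOAc/EtOH, rt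
Reagents that add atoms: none
Why: Hydrogenolysis of the benzyl ether; the acetate and both remaining C–O bonds are inert and no alkene is left in the molecule.

Step 17
Reactants: 21 6α-acetoxy-9β-(2-hydroxyethyl)-4,4,8α,10β-tetramethyl-trans-decalin-9α-ol
Product: 22 6α-acetoxy-9β-(2-iodoethyl)-4,4,8α,10β-tetramethyl-trans-decalin-9α-ol (labdane numbering; 5S,6S,8R,9R,10S)
Conditions: I2, PPh3, imidazole, CH2Cl2, 0 °C → rt
Reagents that add atoms: iodine, II
Why: Garegg–Samuelsson iodination: the primary alcohol is activated as an alkoxyphosphonium ion and displaced by iodide; the tertiary alcohol cannot be displaced and the acetate is inert.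

Step 18
Reactants: 22 6α-acetoxy-9β-(2-iodoethyl)-4,4,8α,10β-tetramethyl-trans-decalin-9α-ol; 23 3-bromofuran-2(5H)-one
Product: 24 6α-acetoxy-9α-hydroxylabd-13-en-16,15-olide, (1S,3R,4R,4aS,8aS)-4-hydroxy-3,4a,8,8-tetramethyl-4-[2-(2-oxo-2,5-dihydrofuran-3-yl)ethyl]decahydronaphthalen-1-yl acetate
Conditions: NiBr2(MeOCH2CH2OMe) (10 mol %), 4,4′-di-tert-butyl-2,2′-bipyridine (10 mol %), Zn (2 equiv), NaI (25 mol %), 23 (1.5 equiv), N,N-dimethylacetamide, rt
Reagents that add atoms: none
Why: Nickel-catalysed reductive cross-electrophile coupling of an alkenyl bromide with a primary alkyl iodide. Zerovalent nickel inserts into the C–Br bond of 23, the alkyl radical from 22 is captured at nickel, and reductive elimination forms C12–C13. No base or organometallic reagent is present, so the acetate, the tertiary alcohol and the butenolide survive.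

## Compound list

1 | 2,2-dimethoxyacetaldehyde | COC(OC)C=O | starting material
2 | methyl 2-(triphenylphosphoranylidene)propanoate | COC(=O)C(C)=P(c1ccccc1)(c1ccccc1)c1ccccc1 | starting material
3 | methyl (E)-4,4-dimethoxy-2-methylbut-2-enoate | COC(=O)/C(C)=C/C(OC)OC | intermediate
4 | methyl (E)-2-methyl-4-oxobut-2-enoate | COC(=O)/C(C)=C/C=O | intermediate
5 | 4-methylpenta-1,3-diene | C=CC=C(C)C | starting material
6 | methyl (1S,6S)-6-formyl-1,5,5-trimethylcyclohex-3-ene-1-carboxylate | O=C[C@H]1C(C)(C)C=CC[C@]1(C)C(=O)OC | intermediate
7 | methyl (1S,2S)-2-formyl-1,3,3-trimethylcyclohexane-1-carboxylate | O=C[C@H]1C(C)(C)CCC[C@]1(C)C(=O)OC | intermediate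
8 | methyl (1S,2S)-2-{(1S)-1-[bis(isopinocampheyl)boranyloxy]but-3-en-1-yl}-1,3,3-trimethylcyclohexane-1-carboxylate | C=CC[C@H](OB([C@@H]1C[C@@H]2C[C@H]([C@H]1C)C2(C)C)[C@@H]1C[C@@H]2C[C@H]([C@H]1C)C2(C)C)[C@H]1C(C)(C)CCC[C@]1(C)C(=O)OC | intermediate (not isolated)
9 | methyl (1S,2S)-2-[(1S)-1-hydroxybut-3-en-1-yl]-1,3,3-trimethylcyclohexane-1-carboxylate | C=CC[C@H](O)[C@H]1C(C)(C)CCC[C@]1(C)C(=O)OC | intermediate
10 | methyl (1S,2S)-2-[(1S)-1-(tert-butyldimethylsilyloxy)but-3-en-1-yl]-1,3,3-trimethylcyclohexane-1-carboxylate | C=CC[C@H](O[Si](C)(C)C(C)(C)C)[C@H]1C(C)(C)CCC[C@]1(C)C(=O)OC | intermediate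
11 | (1S,2S)-2-[(1S)-1-(tert-butyldimethylsilyloxy)but-3-en-1-yl]-1,3,3-trimethylcyclohexane-1-carboxylic acid | C=CC[C@H](O[Si](C)(C)C(C)(C)C)[C@H]1C(C)(C)CCC[C@]1(C)C(=O)O | intermediate
12 | 1-{(1S,2S)-2-[(1S)-1-(tert-butyldimethylsilyloxy)but-3-en-1-yl]-1,3,3-trimethylcyclohexyl}ethan-1-one | C=CC[C@H](O[Si](C)(C)C(C)(C)C)[C@H]1C(C)(C)CCC[C@]1(C)C(C)=O | intermediate
13 | 3-(benzyloxy)-1-{(1S,2S)-2-[(1S)-1-(tert-butyldimethylsilyloxy)but-3-en-1-yl]-1,3,3-trimethylcyclohexyl}propan-1-one | C=CC[C@H](O[Si](C)(C)C(C)(C)C)[C@H]1C(C)(C)CCC[C@]1(C)C(=O)CCOCc1ccccc1 | intermediate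
14 | 3-(benzyloxy)-1-{(1S,2S)-2-[(1S)-1-(tert-butyldimethylsilyloxy)-3,4-dihydroxybutyl]-1,3,3-trimethylcyclohexyl}propan-1-one (both epimers at the new carbinol) | OCC(O)C[C@H](O[Si](C)(C)C(C)(C)C)[C@H]1C(C)(C)CCC[C@]1(C)C(=O)CCOCc1ccccc1 | intermediate (not isolated)
15 | (3S)-3-[(1S,2S)-2-(3-benzyloxypropanoyl)-2,6,6-trimethylcyclohexyl]-3-(tert-butyldimethylsilyloxy)propanal | O=CC[C@H](O[Si](C)(C)C(C)(C)C)[C@H]1C(C)(C)CCC[C@]1(C)C(=O)CCOCc1ccccc1 | intermediate
16 | 9β-(2-benzyloxyethyl)-6α-(tert-butyldimethylsilyloxy)-9α-hydroxy-4,4,10β-trimethyl-trans-decalin-8-one (5S,6S,9S,10S) | CC(C)(C)[Si](C)(C)O[C@H]1CC(=O)[C@](O)(CCOCc2ccccc2)[C@@]2(C)CCCC(C)(C)[C@H]12 | intermediate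
17 | 9β-(2-benzyloxyethyl)-6α-(tert-butyldimethylsilyloxy)-4,4,10β-trimethyl-8-methylidene-trans-decalin-9α-ol (5S,6S,9R,10S) | CC(C)(C)[Si](C)(C)O[C@H]1CC(=C)[C@](O)(CCOCc2ccccc2)[C@@]2(C)CCCC(C)(C)[C@H]12 | intermediate
18 | 9β-(2-benzyloxyethyl)-6α-(tert-butyldimethylsilyloxy)-4,4,8α,10β-tetramethyl-trans-decalin-9α-ol (5S,6S,8R,9R,10S) | CC(C)(C)[Si](C)(C)O[C@H]1C[C@@H](C)[C@](O)(CCOCc2ccccc2)[C@@]2(C)CCCC(C)(C)[C@H]12 | intermediate
19 | 9β-(2-benzyloxyethyl)-4,4,8α,10β-tetramethyl-trans-decalin-6α,9α-diol (5S,6S,8R,9R,10S) | O[C@H]1C[C@@H](C)[C@](O)(CCOCc2ccccc2)[C@@]2(C)CCCC(C)(C)[C@H]12 | intermediate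
20 | 6α-acetoxy-9β-(2-benzyloxyethyl)-4,4,8α,10β-tetramethyl-trans-decalin-9α-ol (5S,6S,8R,9R,10S) | CC(=O)O[C@H]1C[C@@H](C)[C@](O)(CCOCc2ccccc2)[C@@]2(C)CCCC(C)(C)[C@H]12 | intermediate
21 | 6α-acetoxy-9β-(2-hydroxyethyl)-4,4,8α,10β-tetramethyl-trans-decalin-9α-ol (5S,6S,8R,9R,10S) | CC(=O)O[C@H]1C[C@@H](C)[C@](O)(CCO)[C@@]2(C)CCCC(C)(C)[C@H]12 | intermediate
22 | 6α-acetoxy-9β-(2-iodoethyl)-4,4,8α,10β-tetramethyl-trans-decalin-9α-ol (5S,6S,8R,9R,10S) | CC(=O)O[C@H]1C[C@@H](C)[C@](O)(CCI)[C@@]2(C)CCCC(C)(C)[C@H]12 | intermediate
23 | 3-bromofuran-2(5H)-one | O=C1OCC=C1Br | starting material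
24 | 6α-acetoxy-9α-hydroxylabd-13-en-16,15-olide (5S,6S,8R,9R,10S) | CC(=O)O[C@H]1C[C@@H](C)[C@](O)(CCC2=CCOC2=O)[C@@]2(C)CCCC(C)(C)[C@H]12 | target

## Step count and least certain steps

Total: 18 steps. Longest linear sequence: 18 steps (1 to 24).

**Step 11 (key step).** The C9 ketone sits beside the quaternary C10 and may be attacked too slowly. The acyl-anion equivalent would then be diverted into aldehyde dimerisation, or base-induced β-elimination of silanol or benzyl alcohol would consume the substrate; closure to the chain-axial C9 epimer is the second concern. Fallback, from 15 back to 16: SmI2 in THF/t-BuOH couples the two carbonyls as ketyls to give the cis diol 12-(benzyloxy)-6α-(tert-butyldimethylsilyloxy)-13,14,15,16,17-pentanorlabdane-8α,9α-diol F1. Parikh–Doering oxidation (SO3·pyridine, DMSO, iPr2NEt) of the secondary C8 alcohol then returns 16. The same bond and ring form, by a one-electron mechanism without base.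

**Step 3.** The (Z)-methyl group of the diene strains the s-cis conformer, so cycloaddition may be slow; the strongly acidic catalyst can start cationic polymerisation of the diene, and face selection on a β,β-disubstituted enal may be modest. Fallback, from 4 and 5 back to 9: an achiral Lewis acid (EtAlCl2 or BF3·OEt2, or heat under pressure) gives 6 together with its enantiomer, methyl (1R,6R)-6-formyl-1,5,5-trimethylcyclohex-3-ene-1-carboxylate F2. Hydrogenation as in step 4 gives 7 and methyl (1R,2R)-2-formyl-1,3,3-trimethylcyclohexane-1-carboxylate F3. The reagent-controlled allylboration of step 5 then gives 9 and its diastereomer methyl (1R,2R)-2-[(1S)-1-hydroxybut-3-en-1-yl]-1,3,3-trimethylcyclohexane-1-carboxylate F4, which are separated by chromatography. This is a resolution at the allylation stage in place of asymmetric catalysis.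

**Step 12.** The ketone is flanked by a fully substituted carbinol and may react slowly; the Lewis-acidic medium could promote the acyloin shift or loss of silanol. Fallback, from 16 back to 17 (Peterson olefination): Me3SiCH2Li with CeCl3 in THF at −78 °C adds to the ketone from the open α face to give 12-(benzyloxy)-6α-(tert-butyldimethylsilyloxy)-8α-[(trimethylsilyl)methyl]-13,14,15,16,17-pentanorlabdane-8β,9α-diol F5. KH in THF then eliminates silanolate to give 17.

**Step 13.** Hydrogen delivery to the C8 radical from the β face is impeded by the axial C10 methyl, so facial selectivity may be poor and the axial-methyl epimer may form. Fallback, from 17 back to 22, by way of an enone that is reduced under thermodynamic control: Bu4NF removes the silyl group to give 12-(benzyloxy)-13,14,15,16-tetranorlabd-8(17)-ene-6α,9α-diol F6, and Parikh–Doering oxidation of the secondary alcohol gives 12-(benzyloxy)-9α-hydroxy-13,14,15,16-tetranorlabd-8(17)-en-6-one F7. 1,8-Diazabicyclo[5.4.0]undec-7-ene moves the alkene into conjugation, giving 12-(benzyloxy)-9α-hydroxy-13,14,15,16-tetranorlabd-7-en-6-one F8. The tertiary hydroxyl is first converted into its lithium alkoxide (LiN(SiMe3)2), which is not a leaving group; Li in NH3/THF with EtOH then reduces the enone with protonation of the C8 carbanion to the equatorial 8α-methyl arrangement, reduces the ketone to the equatorial alcohol and cleaves the benzyl ether, giving 13,14,15,16-tetranorlabdane-6α,9α,12-triol F9. I2, PPh3 and imidazole convert the primary alcohol into 12-iodo-13,14,15,16-tetranorlabdane-6α,9α-diol F10, and Ac2O with 4-(dimethylamino)pyridine acetylates O6 to give 22.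

**Step 18.** The alkenyl bromide is also a Michael acceptor, so radical conjugate addition, hydrodehalogenation of either partner or dimerisation of the alkyl fragment may compete with cross-coupling. Fallback, from 22 back to 24, by enolate alkylation and sulfoxide elimination: the preformed lithium enolate of 3-(phenylsulfanyl)oxolan-2-one (LiN(SiMe3)2, THF/HMPA, −78 → 0 °C, excess) is alkylated by 22 to give 6α-acetoxy-9α-hydroxy-13-(phenylsulfanyl)labdan-16,15-olide F11. 3-Chloroperoxybenzoic acid gives the sulfoxide 6α-acetoxy-9α-hydroxy-13-(phenylsulfinyl)labdan-16,15-olide F12. Heating in toluene eliminates the sulfenic acid toward the ring methylene and gives 24.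

## Further compounds

F1 | step 11 | 12-(benzyloxy)-6α-(tert-butyldimethylsilyloxy)-13,14,15,16,17-pentanorlabdane-8α,9α-diol | CC(C)(C)[Si](C)(C)O[C@H]1C[C@@H](O)[C@](O)(CCOCc2ccccc2)[C@@]2(C)CCCC(C)(C)[C@H]12
F2 | step 3 | methyl (1R,6R)-6-formyl-1,5,5-trimethylcyclohex-3-ene-1-carboxylate | O=C[C@@H]1C(C)(C)C=CC[C@@]1(C)C(=O)OC
F3 | step 3 | methyl (1R,2R)-2-formyl-1,3,3-trimethylcyclohexane-1-carboxylate | O=C[C@@H]1C(C)(C)CCC[C@@]1(C)C(=O)OC
F4 | step 3 | methyl (1R,2R)-2-[(1S)-1-hydroxybut-3-en-1-yl]-1,3,3-trimethylcyclohexane-1-carboxylate | C=CC[C@H](O)[C@@H]1C(C)(C)CCC[C@@]1(C)C(=O)OC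
F5 | step 12 | 12-(benzyloxy)-6α-(tert-butyldimethylsilyloxy)-8α-[(trimethylsilyl)methyl]-13,14,15,16,17-pentanorlabdane-8β,9α-diol | CC(C)(C)[Si](C)(C)O[C@H]1C[C@@](O)(C[Si](C)(C)C)[C@](O)(CCOCc2ccccc2)[C@@]2(C)CCCC(C)(C)[C@H]12
F6 | step 13 | 12-(benzyloxy)-13,14,15,16-tetranorlabd-8(17)-ene-6α,9α-diol | O[C@H]1CC(=C)[C@](O)(CCOCc2ccccc2)[C@@]2(C)CCCC(C)(C)[C@H]12
F7 | step 13 | 12-(benzyloxy)-9α-hydroxy-13,14,15,16-tetranorlabd-8(17)-en-6-one | O=C1CC(=C)[C@](O)(CCOCc2ccccc2)[C@@]2(C)CCCC(C)(C)[C@H]12
F8 | step 13 | 12-(benzyloxy)-9α-hydroxy-13,14,15,16-tetranorlabd-7-en-6-one | O=C1C=C(C)[C@](O)(CCOCc2ccccc2)[C@@]2(C)CCCC(C)(C)[C@H]12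
F9 | step 13 | 13,14,15,16-tetranorlabdane-6α,9α,12-triol (8α-methyl) | O[C@H]1C[C@@H](C)[C@](O)(CCO)[C@@]2(C)CCCC(C)(C)[C@H]12
F10 | step 13 | 12-iodo-13,14,15,16-tetranorlabdane-6α,9α-diol (8α-methyl) | O[C@H]1C[C@@H](C)[C@](O)(CCI)[C@@]2(C)CCCC(C)(C)[C@H]12
F11 | step 18 | 6α-acetoxy-9α-hydroxy-13-(phenylsulfanyl)labdan-16,15-olide (both C13 epimers) | CC(=O)O[C@H]1C[C@@H](C)[C@](O)(CCC2(Sc3ccccc3)CCOC2=O)[C@@]2(C)CCCC(C)(C)[C@H]12
F12 | step 18 | 6α-acetoxy-9α-hydroxy-13-(phenylsulfinyl)labdan-16,15-olide (mixture of sulfoxide diastereomers) | CC(=O)O[C@H]1C[C@@H](C)[C@](O)(CCC2(S(=O)c3ccccc3)CCOC2=O)[C@@]2(C)CCCC(C)(C)[C@H]12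
A1 | alternative 1 | (1R,5R)-verbenone | O=C1C=C(C)[C@H]2C[C@@H]1C2(C)C
A2 | alternative 1 | 4-allyl-4,6,6-trimethylbicyclo[3.1.1]heptan-2-one from A1, allyl group anti to the dimethyl bridge | O=C1C[C@@](C)(CC=C)[C@H]2C[C@@H]1C2(C)C
A3 | alternative 1 | 2α-chloro-4,4,10β-trimethyl-trans-decalin-8-one (labdane numbering) | C1CC(=O)C[C@@]2(C)C[C@@H](Cl)CC(C)(C)[C@H]12
A4 | alternative 2 | methyl (6E)-7,11-dimethyl-3-oxododeca-6,10-dienoate | COC(=O)CC(=O)CC/C=C(\C)CCC=C(C)C
A5 | alternative 2 | methyl 5,5,8a-trimethyl-2-oxo-trans-decahydronaphthalene-1-carboxylate | C1CC(=O)[C@H](C(=O)OC)[C@@]2(C)CCCC(C)(C)[C@H]12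
A6 | alternative 3 | 2,6-dimethyl-1,4-benzoquinone | CC1=CC(=O)C=C(C)C1=O
A7 | alternative 3 | cis-2,5,5,8a-tetramethyl-4a,5,8,8a-tetrahydronaphthalene-1,4-dione | O=C1C=C(C)C(=O)[C@@]2(C)CC=CC(C)(C)[C@@H]12
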